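The leftover substrate is what I look at first in these flasks, since each product forms in proportion to what stands of its own hand of substrate.

all flasks: left-handed substrate 0.20 M; solid reagent 2.50 equiv; catalyst 1.4 mol%; added ligand 8.0 mM; right-handed substrate 0.20 M; time 6.0 min
- Monday's: temperature 30 °C
- Sunday's: temperature 70 °C
- Friday's: temperature 50 °C

1. the flask with the highest excess of left-handed product over right-handed product ("all alike" if they lie within 1.5 percentage points) (Monday's / Sunday's / Friday's / all alike)
2. excess of left-handed product over right-handed product at the end, Monday's
3. excess of left-handed product over right-handed product at the end, Sunday's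
4. excess of left-handed product over right-handed product at the end, Friday's

- catalyst is single-handed; left-handed substrate and right-handed substrate are mirror images of each other, charged as a racemate, each of them at the stated concentration
- given per volume of solution although it is solid: solid reagent
- the constants hold at 50 °C; other temperatures follow from the activation energies and enthalpies
- at the start none of the solid reagent is in solution
- an excess is the difference of the two amounts in percent of their sum
- an excess is below zero if the other one leads

    solid reagent ⇌ partner, rate k1*(cs1 - [partner]) while solid is left; crystals form when [partner] > cs1 (cs1 = 0.16 M, k1 = 0.051 s⁻¹)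
    partner + catalyst + right-handed substrate → catalyst + right-handed product (k2 = 1.7 L² mol⁻² s⁻¹, Ea2 = 57.0 kJ mol⁻¹)
    partner → decomposed reagent (k3 = 6.6 × 10⁻⁴ s⁻¹, Ea3 = 97.0 kJ mol⁻¹)
    partner + catalyst + left-handed substrate → catalyst + left-handed product (k4 = 3.1 L² mol⁻² s⁻¹, Ea4 = 37.0 kJ mol⁻¹)
    left-handed substrate ⇌ right-handed substrate (k5 = 0.0040 s⁻¹, Ea5 = 104 kJ mol⁻¹)
    catalyst + added ligand ⇌ idle complex, settled at all times (K6 = 170 L mol⁻¹, ΔH6 = −14.0 kJ mol⁻¹)
    (constants at 50 °C)

The two products form at rates that share c(partner) and c(catalyst), so these cancel in the ratio of the rates. While c(left-handed substrate) equals c(right-handed substrate), the products stand in the ratio of the two constants at the flask's temperature, and the excess is that ratio minus one over that ratio plus one.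

The ratio is 1.82 at 50 °C, and it moves with the difference of activation energies, 20.0 kJ mol⁻¹. Monday's selectivity factor, the left-handed step's constant over the right-handed step's at that flask's temperature, is 2.98. Moved the same way, it becomes 1.18 on Sunday's and 1.82 on Friday's.

My excesses are 49.7 % for Monday's, 8.33 % for Sunday's and 29.2 % for Friday's, so I expect Monday's to lead.

This needs level substrates. In Sunday's flask the two substrates relax into each other, by their interconversion taken by itself, with a half-life of 0.151 min, far shorter than the 6.0 min allowed, so I expect them level there. In Monday's flask that half-life is 18.6 min, longer than the time allowed, so a small lead of right-handed substrate can stand, and I expect Monday's a little under my figure.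

The forecast names Monday's and gives 49 % for Monday's, 8.2 % for Sunday's and 28 % for Friday's, holding that “Depletion of the faster enantiomer, countered by racemization, gives small corrections”. With its small depletion correction, its Monday's figure stands below mine.

The flasks give 48.9 % on Monday's, 8.19 % on Sunday's and 28.1 % on Friday's, so Monday's leads.

At 6.00 min, Monday's flask keeps 93 % of its left-handed substrate and 97 % of its right-handed substrate. Multiplying Monday's selectivity factor by that ratio gives 2.85, which means an excess of 48.0 % for the product forming at that moment. Monday's whole-run excess lies above this and below the level-substrate figure.

For the repeat of Sunday's at 45 °C, the selectivity factor moves to 2.05, an excess of 34.4 % with level substrates. With that flask's leftover of 86 % against 90 %, the excess of the product forming at the end is 32.4 %. The simulated flask gives a whole-run excess of 33.2 %.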